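## Analysis of the target

Compound 22 is a 3,5,6,7-tetrahydrobenzofuran-4(2H)-one. A dihydrofuran ring (O1, C2, C3, C3a, C7a) is fused through the C3a=C7a enol ether bond to a cyclohexenone (C3a, C4 to C7, C7a), so that O1–C7a=C3a–C4=O is a vinylogous ester. C5, next to the C4 carbonyl, carries a secondary hydroxyl (5R). C2 (2S) carries a ten-carbon chain that starts with the tertiary carbinol C1' (1'S, methyl and hydroxyl) and runs through two E-trisubstituted alkenes, C4'=C5' and C8'=C9', to the carboxyl carbon C10'. C2 and C1' are vicinal and must be set relative to each other, whereas C5 is separated from C2 by the enol ether and three ring bonds and cannot be controlled by relay from either. The sensitive functions are the α-ketol (epimerisation at C5, oxidation to the diosphenol), the vinylogous ester (opened by hydroxide, hydrolysed by strong aqueous acid), the tertiary alcohol β to O1 and the conjugated acid. The main difficulty is C1': its three carbon substituents are a methyl group and two chains of similar size, so a carbonyl addition at this carbon is hard to steer. The plan rests on the fact that C1' carries, besides methyl and hydroxyl, two two-carbon arms: C2–C3 inside the dihydrofuran ring and C2'–C3' at the start of the chain. Drawn as two vinyl groups, these arms make C1' achiral, and the C2/C1' pair becomes 3-methylpenta-1,4-dien-3-ol 4, in which one enantioselective oxidation of one vinyl group can create both centres at once.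

## Retrosynthetic reasoning

**22 from 21.** The last operation should only uncover the two hydroxyls. Silyl ethers on the C5 and C1' oxygens can be removed by buffered fluoride, which neither enolises C5 nor opens the vinylogous ester. An ester at C10' would need hydroxide at this stage, so the carboxyl group is carried free.

**C3'–C4' (21 from 12 and 19).** The chain is cut between the sp3 carbon C3' and the alkene carbon C4'. C3' is the end of the vinyl arm left over from the desymmetrisation, so hydroboration turns it into the nucleophile of a B-alkyl Suzuki–Miyaura coupling (through borane 20). The geometry of C4'=C5' is fixed beforehand in alkenyl iodide 19 and transferred with retention. A cut at C2'–C3' or inside the dienoic acid would not use the vinyl group as a handle. The cut also makes the route convergent and places the whole chain, already at the acid oxidation level, in one fragment.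

**Fragment 19.** The C8'=C9' bond is cut by a Wittig disconnection to aldehyde 16 and stabilised ylide 17, which leads to E-enoate 18. The C5'–methyl and C4'–iodine bonds go back to alkyne 13 by syn methylmetalation and iodination (through 14 and 15). Both alkene geometries therefore come from reactions whose stereochemical course is fixed by mechanism.

**C5–O (12 from 11 from 9).** The C5 oxygen is removed to leave the unsubstituted vinylogous ester 9. In the forward direction, kinetic deprotonation of 9 gives the α' enolate 10 at C5, so the position of the new oxygen is not in doubt. Its configuration has to come from the oxidant, because C2 and C1' are remote. Placing this step after the bicycle and before the chain is attached keeps strong base away from the enoic acid and lets the ring be made from a symmetric dione.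

**C3–C3a and O1–C7a (9 from 6 and 7).** The dihydrofuran is opened at the enol ether bond O1–C7a and at C3–C3a. This leads to dione 7 and a terminal epoxide whose CH2 is C3 and whose oxygen is O1 (through 8). Because 7 is symmetric, either carbonyl gives the same ring. The tertiary oxygen on C1' is silylated first (6), so that only the C2 oxygen can close the ring and the epoxide cannot migrate. The forward step has to achieve C- rather than O-alkylation of the dione.

**C2–O and C3–O (6 from 5 from 4, the key disconnection).** Removing the epoxide oxygen from 5 gives dienol 4, in which C1' is no longer a stereocentre. In the forward direction one directed, enantioselective epoxidation has to choose one of two enantiotopic vinyl groups and one of its faces, which sets C2 and C1' together. The untouched vinyl group is exactly the C2'–C3' unit needed for the coupling. No other disconnection of the C2/C1' pair removes both centres in one step.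

**4 from 1 and 2.** Dienol 4 is cut at both C1'–vinyl bonds to ester 1 and two equivalents of Grignard reagent 2 (through enone 3).

## Alternatives that were turned down

**Alternative 1:** Three-component ylide annulation.
- Disconnection: all three bonds that close the dihydrofuran (C3a–C3, C3–C2, O1–C2) are cut at once. This leaves dione 7, formaldehyde A3 as C3, and bromomethyl ketone A2, made from geranylacetone A1; the CH2Br carbon of A2 becomes C2 and its carbonyl becomes C1'.
- Forward key step: a cinchona-derived tertiary amine quaternises A2. The ammonium ylide adds to the 2-methylene dione formed in the flask from 7 and A3, and the enolate oxygen displaces the ammonium group at C2 to give ketone A4.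
- For it: three bonds and the ring form in one flask, A1 is a cheap terpene ketone that brings twelve of the thirteen side-chain carbons, and a later methyl Grignard addition to the C1' ketone could use O1 as a chelating group.
- Against it:
  - C2 of A4 is α to a ketone and bears O1, so it can epimerise under the basic conditions that form it.
  - With an unsubstituted methylene acceptor only the ylide carbon is stereogenic, and it can equilibrate before ring closure.
  - The methylene dione is also captured by a second molecule of 7.
  - C1' is set afterwards by substrate control, with the C4 carbonyl as a competing electrophile.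
  - The distal dimethyl alkene must be oxidised to the E-acid late, next to a second trisubstituted alkene.
  - C5 still needs hydroxylation.
- Comparison: this alternative is stronger in convergence of the ring synthesis and in cost of carbon. The chosen route sets C2 and C1' in one catalyst-controlled event and brings the chain terminus in already oxidised.

**Alternative 2:** Chiral-pool C5 and Dieckmann closure.
- Disconnection: the carbocycle is cut at C3a–C4. C5 comes from the chiral pool as an α-silyloxy ester, and the C2/C1' diol is carried as an acetonide.
- Forward key step: an alkoxide base forms the ketone enolate at C3a, which attacks the C4 ester and closes the six-membered ring as a 2-alkyl-4-silyloxycyclohexane-1,3-dione.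
- A structural point: in the form first drawn, A5, the tether between the dione carbon and the dioxolane has two CH2 groups. That is one more than the single C3 bridge of 22 and would close to a six-membered oxygen ring. The comparison is therefore made for the lower homologue A6.
- For it: the C5 configuration is secured from the start. On this point it is stronger than the chosen route, which relies on a late reagent-controlled hydroxylation.
- Against it:
  - The dione A6 is unsymmetrical, so cyclodehydration can take place at either carbonyl, and nothing obvious directs it to the one that leaves the silyloxy carbon next to the remaining ketone.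
  - C5 is α to an ester and then to a dione carbonyl under strong base, with risk of epimerisation and β-elimination.
  - The acyclic keto ester needs a long linear sequence.
  - The C2/C1' diol still needs its own asymmetric method, so the central problem is moved, not solved.
- Comparison: the chosen route uses the symmetric dione 7, fixes the ring regiochemistry before C5 is oxidised and needs fewer steps.

**Alternative 3:** Payne-relayed epoxide annulation.
- Disconnection: C3–C3a and O1–C7a, as in the chosen plan, but the electrophile is a 2,3-epoxy alcohol that carries the whole chain, A9, made by Sharpless epoxidation of a farnesol.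
- Forward key step: in aqueous base A9 equilibrates by Payne rearrangement with its terminal epoxide isomer. The dione enolate opens that isomer at CH2, and the freed C2 oxygen condenses on a carbonyl to give A10.
- For it: all fifteen side-chain carbons come from one commercial terpene alcohol, the asymmetric step is a well-established Sharpless epoxidation of a primary allylic alcohol, and the sequence is shorter. On reliability of the asymmetric step and on step count this alternative is stronger than the chosen route.
- Against it:
  - Because C2 is inverted in the Payne step, the (2S,1'S) configuration of 22 maps onto the cis-epoxide. The substrate must therefore be the 2Z isomer A7, which is costlier as a pure isomer and a poorer Sharpless substrate than (2E,6E)-farnesol A8.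
  - The Payne equilibrium favours the internal epoxide with the primary alcohol, so the reactive terminal isomer is a minor partner.
  - A weakly nucleophilic dione enolate has to meet a lipophilic C15 substrate in strongly basic water.
  - The tertiary hydroxyl must stay free and can compete for ring closure.
  - The distal dimethyl alkene must be oxidised selectively to the E-acid after the α-ketol and the vinylogous ester are in place.
- Comparison: the chosen route offers in its place a terminal epoxide that needs no migration, a capped tertiary oxygen, a chain terminus that arrives as the acid with both geometries fixed, and a late, convergent coupling.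

Key step: step 2

Remark on the chemistry: the sense of induction of the hafnium ligand in step 2 and of the oxaziridine in step 5 is assumed as written; should either prove opposite, the mirror-image ligand or reagent is used with no other change.

## Route

Step 1
Reactants: 1 ethyl acetate; 2 vinylmagnesium bromide
Product: 4 3-methylpenta-1,4-dien-3-ol, via but-3-en-2-one 3 (not isolated)
Conditions: vinylmagnesium bromide (2.2 equiv), THF, 0 °C to rt; aq. NH4Cl
Reagents that add atoms: none
Why: Double Grignard addition to an ester: the first equivalent gives enone 3 by loss of ethoxide, and 3 is more electrophilic than 1 and takes up the second equivalent by 1,2-addition. No stereocentre is formed.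

Step 2
Reactants: 4 3-methylpenta-1,4-dien-3-ol
Product: 5 (2S)-2-[(2S)-oxiran-2-yl]but-3-en-2-ol
Conditions: Hf(OtBu)4 (10 mol%), N,N'-[(1R,2R)-cyclohexane-1,2-diyl]bis(N-hydroxy-2,2-diphenylacetamide) (12 mol%), cumene hydroperoxide (1.3 equiv), MgO, toluene, 0 °C
Reagents that add atoms: cumene hydroperoxide, CC(C)(OO)c1ccccc1
Why: Proposed new method: the hydroxyl of 4 exchanges for a tert-butoxide on tetravalent hafnium, which is also held by the chelating bishydroxamate and binds the cumyl peroxide, and the peroxide oxygen remote from the cumyl group is passed to one vinyl group inside this assembly. The closest known reactions are the hafnium–bishydroxamic acid epoxidation and kinetic resolution of tertiary allylic alcohols and the Sharpless desymmetrisation of secondary divinyl carbinols; a tertiary divinyl carbinol has not been shown in either. The oxirane closes by concerted transfer of a single oxygen atom to C2 and C3 of the alkene, a [2+1] addition with no open intermediate. C2 is controlled by the alkene face that the ligand leaves open to the bound peroxide, and C1' by which of the two enantiotopic vinyl groups reacts, that is by how the ligand places the spectator methyl and vinyl groups. The step therefore needs group and face selection together (one of four stereoisomers) and a stop after one oxidation; the coordinating hydroxyl confines the oxidant to the allylic alkenes, and the resolution of racemic tertiary allylic alcohols by this catalyst type indicates that it can tell two spectator substituents apart. The minor enantiomer still holds the vinyl group that the catalyst prefers, so it should be consumed faster in a second epoxidation and the enantiomeric purity of 5 should rise with conversion; diastereomers are not removed in this way and have to be separated.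

Step 3
Reactants: 5 (2S)-2-[(2S)-oxiran-2-yl]but-3-en-2-ol
Product: 6 triethyl{[(2S)-2-[(2S)-oxiran-2-yl]but-3-en-2-yl]oxy}silane
Conditions: TESOTf (1.2 equiv), 2,6-lutidine (2 equiv), CH2Cl2, −78 °C
Reagents that add atoms: triethylsilyl trifluoromethanesulfonate, CC[Si](CC)(CC)OS(=O)(=O)C(F)(F)F
Why: Silylation of a tertiary alcohol with a silyl triflate and a hindered pyridine base; at −78 °C the hydroxyl should react much faster than the oxirane is activated. The ether blocks Payne rearrangement and ring closure through the tertiary oxygen in step 4 and makes the volatile, water-soluble 5 easier to handle.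

Step 4
Reactants: 6 triethyl{[(2S)-2-[(2S)-oxiran-2-yl]but-3-en-2-yl]oxy}silane; 7 cyclohexane-1,3-dione
Product: 9 (2S)-2-[(2S)-2-(triethylsilyloxy)but-3-en-2-yl]-3,5,6,7-tetrahydro-1-benzofuran-4(2H)-one, via hydroxyalkyl dione 8 (not isolated)
Conditions: 7 (3 equiv), NaOH (1.5 equiv), EtOH/H2O 1:1, 70 °C; NaH2PO4 work-up; then PPTS (10 mol%), 4 Å MS, toluene, 60 °C
Reagents that add atoms: none
Why: C-alkylation of the 1,3-dione enolate by SN2 opening of the terminal epoxide at its CH2 (C2 is not touched and keeps its configuration), then hemiketal formation by the C2 hydroxyl (5-exo-trig addition to C=O) and acid-catalysed dehydration to the vinylogous ester. The dione/enolate buffer keeps the new hydroxyl protonated, which holds back 1,2-silyl migration, and because 7 is symmetric either carbonyl gives the same ring.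

Step 5
Reactants: 9 (2S)-2-[(2S)-2-(triethylsilyloxy)but-3-en-2-yl]-3,5,6,7-tetrahydro-1-benzofuran-4(2H)-one
Product: 11 (2S,5R)-5-hydroxy-2-[(2S)-2-(triethylsilyloxy)but-3-en-2-yl]-3,5,6,7-tetrahydro-1-benzofuran-4(2H)-one, via lithium dienolate 10 (not isolated)
Conditions: LiN(iPr)2 (1.1 equiv), THF, −78 °C; then (+)-(camphorsulfonyl)oxaziridine (1.3 equiv), −78 to −40 °C; aq. NH4Cl
Reagents that add atoms: (+)-(camphorsulfonyl)oxaziridine, CC1(C)[C@@H]2CC[C@]13CS(=O)(=O)N4O[C@@]34C2
Why: Kinetic deprotonation of the vinylogous ester at the α' carbon C5 and asymmetric enolate hydroxylation with an enantiopure N-sulfonyloxaziridine (Davis oxidation); C5 is set by reagent control because C2 and C1' are too far away to bias the planar dienolate. The ketimine by-product is too hindered to add the enolate, and the C5 epimers are diastereomers, so a minor isomer can be removed by chromatography.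

Step 6
Reactants: 11 (2S,5R)-5-hydroxy-2-[(2S)-2-(triethylsilyloxy)but-3-en-2-yl]-3,5,6,7-tetrahydro-1-benzofuran-4(2H)-one
Product: 12 (2S,5R)-5-(triethylsilyloxy)-2-[(2S)-2-(triethylsilyloxy)but-3-en-2-yl]-3,5,6,7-tetrahydro-1-benzofuran-4(2H)-one
Conditions: TESCl (1.3 equiv), imidazole (2 equiv), DMAP (cat.), DMF, 0 °C to rt
Reagents that add atoms: chlorotriethylsilane, CC[Si](Cl)(CC)CC
Why: Standard silylation of a secondary α-hydroxy ketone with a silyl chloride and imidazole. It removes the acidic O–H before the hydroboration and adds steric cover to the C4 carbonyl.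

Step 7
Reactants: 13 pent-4-yn-1-ol
Product: 15 (E)-5-iodo-4-methylpent-4-en-1-ol, via alkenylalane 14 (not isolated)
Conditions: AlMe3 (3 equiv), Cp2ZrCl2 (0.25 equiv), CH2Cl2, 0 °C to rt; then I2, THF, −30 to 0 °C; aq. NaHCO3/Na2S2O3
Reagents that add atoms: trimethylaluminium, C[Al](C)C; iodine, II
Why: Zirconium-catalysed methylalumination of a terminal alkyne (Negishi carboalumination) adds methyl and aluminium syn with the metal on the terminal carbon, and iodinolysis replaces aluminium with retention, which fixes the E geometry of the future C4'=C5' bond. The hydroxyl is carried as its aluminium alkoxide.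

Step 8
Reactants: 15 (E)-5-iodo-4-methylpent-4-en-1-ol
Product: 16 (E)-5-iodo-4-methylpent-4-enal
Conditions: TEMPO (10 mol%), PhI(OAc)2 (1.1 equiv), CH2Cl2, rt
Reagents that add atoms: none
Why: Oxoammonium-mediated oxidation of a primary alcohol, which stops at the aldehyde and leaves the alkenyl iodide alone.

Step 9
Reactants: 16 (E)-5-iodo-4-methylpent-4-enal; 17 ethyl 2-(triphenylphosphoranylidene)propanoate
Product: 18 ethyl (2E,6E)-7-iodo-2,6-dimethylhepta-2,6-dienoate
Conditions: 17 (1.2 equiv), CH2Cl2, rt to 40 °C
Reagents that add atoms: none
Why: Wittig olefination with a stabilised, α-branched ylide, which should give the E-trisubstituted enoate and so sets the C8'=C9' geometry.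

Step 10
Reactants: 18 ethyl (2E,6E)-7-iodo-2,6-dimethylhepta-2,6-dienoate
Product: 19 (2E,6E)-7-iodo-2,6-dimethylhepta-2,6-dienoic acid
Conditions: LiOH (3 equiv), THF/MeOH/H2O, rt; then 1 M HCl to pH 3
Reagents that add atoms: lithium hydroxide, [Li+].[OH-]
Why: Saponification on the simple fragment, where hydroxide can do no harm. The acid is taken into the coupling as its caesium salt, so no ester has to be cleaved once the α-ketol and the vinylogous ester are present.

Step 11
Reactants: 12 (2S,5R)-5-(triethylsilyloxy)-2-[(2S)-2-(triethylsilyloxy)but-3-en-2-yl]-3,5,6,7-tetrahydro-1-benzofuran-4(2H)-one; 19 (2E,6E)-7-iodo-2,6-dimethylhepta-2,6-dienoic acid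
Product: 21 (2E,6E,10S)-2,6-dimethyl-10-(triethylsilyloxy)-10-[(2S,5R)-4-oxo-5-(triethylsilyloxy)-2,3,4,5,6,7-hexahydro-1-benzofuran-2-yl]undeca-2,6-dienoic acid, via B-alkyl-9-BBN 20 (not isolated)
Conditions: 9-BBN (1.5 equiv), THF, 0 °C to rt; then H2O, 19 (1.2 equiv), PdCl2(dppf) (5 mol%), AsPh3 (10 mol%), Cs2CO3 (4 equiv), DMF/H2O, rt; NaH2PO4 work-up
Reagents that add atoms: none
Why: Anti-Markovnikov hydroboration of the monosubstituted alkene with a hindered dialkylborane, then B-alkyl Suzuki–Miyaura coupling with the alkenyl iodide, which forms the C3'–C4' bond with retention of the alkene geometry. The C4 carbonyl is a vinylogous ester flanked by a silyl ether and is expected to be reduced much more slowly than the terminal alkene is hydroborated; the oxygen on C1' is γ to boron, so β-elimination is not possible.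

Step 12
Reactants: 21 (2E,6E,10S)-2,6-dimethyl-10-(triethylsilyloxy)-10-[(2S,5R)-4-oxo-5-(triethylsilyloxy)-2,3,4,5,6,7-hexahydro-1-benzofuran-2-yl]undeca-2,6-dienoic acid
Product: 22 (2E,6E,10S)-10-hydroxy-10-[(2S,5R)-5-hydroxy-4-oxo-2,3,4,5,6,7-hexahydro-1-benzofuran-2-yl]-2,6-dimethylundeca-2,6-dienoic acid
Conditions: HF·pyridine, pyridine, THF, 0 °C to rt
Reagents that add atoms: none
Why: Fluoride cleavage of both triethylsilyl ethers under buffered, non-nucleophilic conditions, which should not enolise C5, open the vinylogous ester or touch the alkenes.

## Compound list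

1 | ethyl acetate | CCOC(C)=O | starting material
2 | vinylmagnesium bromide | C=C[Mg]Br | starting material
3 | but-3-en-2-one | CC(=O)C=C | intermediate
4 | 3-methylpenta-1,4-dien-3-ol | C=CC(C)(O)C=C | intermediate
5 | (2S)-2-[(2S)-oxiran-2-yl]but-3-en-2-ol | C=C[C@](C)(O)[C@@H]1CO1 | intermediate
6 | triethyl{[(2S)-2-[(2S)-oxiran-2-yl]but-3-en-2-yl]oxy}silane | C=C[C@](C)(O[Si](CC)(CC)CC)[C@@H]1CO1 | intermediate
7 | cyclohexane-1,3-dione | O=C1CCCC(=O)C1 | starting material
8 | 2-[(2S,3S)-2-hydroxy-3-methyl-3-(triethylsilyloxy)pent-4-en-1-yl]cyclohexane-1,3-dione | C=C[C@](C)(O[Si](CC)(CC)CC)[C@@H](O)CC1C(=O)CCCC1=O | intermediate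
9 | (2S)-2-[(2S)-2-(triethylsilyloxy)but-3-en-2-yl]-3,5,6,7-tetrahydro-1-benzofuran-4(2H)-one | C=C[C@](C)(O[Si](CC)(CC)CC)[C@@H]1CC2=C(CCCC2=O)O1 | intermediate
10 | lithium (2S)-2-[(2S)-2-(triethylsilyloxy)but-3-en-2-yl]-2,3,6,7-tetrahydro-1-benzofuran-4-olate | C=C[C@](C)(O[Si](CC)(CC)CC)[C@@H]1CC2=C(CCC=C2O[Li])O1 | intermediate
11 | (2S,5R)-5-hydroxy-2-[(2S)-2-(triethylsilyloxy)but-3-en-2-yl]-3,5,6,7-tetrahydro-1-benzofuran-4(2H)-one | C=C[C@](C)(O[Si](CC)(CC)CC)[C@@H]1CC2=C(CC[C@@H](O)C2=O)O1 | intermediate
12 | (2S,5R)-5-(triethylsilyloxy)-2-[(2S)-2-(triethylsilyloxy)but-3-en-2-yl]-3,5,6,7-tetrahydro-1-benzofuran-4(2H)-one | C=C[C@](C)(O[Si](CC)(CC)CC)[C@@H]1CC2=C(CC[C@@H](O[Si](CC)(CC)CC)C2=O)O1 | intermediate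
13 | pent-4-yn-1-ol | C#CCCCO | starting material
14 | dimethyl{(1E)-5-[(dimethylalumanyl)oxy]-2-methylpent-1-en-1-yl}alumane | C[Al](C)/C=C(\C)CCCO[Al](C)C | intermediate
15 | (E)-5-iodo-4-methylpent-4-en-1-ol | C/C(=C\I)CCCO | intermediate
16 | (E)-5-iodo-4-methylpent-4-enal | C/C(=C\I)CCC=O | intermediate
17 | ethyl 2-(triphenylphosphoranylidene)propanoate | CCOC(=O)C(C)=P(c1ccccc1)(c1ccccc1)c1ccccc1 | starting material
18 | ethyl (2E,6E)-7-iodo-2,6-dimethylhepta-2,6-dienoate | C/C(=C\I)CC/C=C(\C)C(=O)OCC | intermediate
19 | (2E,6E)-7-iodo-2,6-dimethylhepta-2,6-dienoic acid | C/C(=C\I)CC/C=C(\C)C(=O)O | intermediate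
20 | 9-{(3S)-3-(triethylsilyloxy)-3-[(2S,5R)-4-oxo-5-(triethylsilyloxy)-2,3,4,5,6,7-hexahydro-1-benzofuran-2-yl]butyl}-9-borabicyclo[3.3.1]nonane | C1CC2CCCC(C1)B2CC[C@](C)(O[Si](CC)(CC)CC)[C@@H]3CC4=C(CC[C@@H](O[Si](CC)(CC)CC)C4=O)O3 | intermediate
21 | (2E,6E,10S)-2,6-dimethyl-10-(triethylsilyloxy)-10-[(2S,5R)-4-oxo-5-(triethylsilyloxy)-2,3,4,5,6,7-hexahydro-1-benzofuran-2-yl]undeca-2,6-dienoic acid | C/C(=C\CC[C@](C)(O[Si](CC)(CC)CC)[C@@H]1CC2=C(CC[C@@H](O[Si](CC)(CC)CC)C2=O)O1)CC/C=C(\C)C(=O)O | intermediate
22 | (2E,6E,10S)-10-hydroxy-10-[(2S,5R)-5-hydroxy-4-oxo-2,3,4,5,6,7-hexahydro-1-benzofuran-2-yl]-2,6-dimethylundeca-2,6-dienoic acid | C/C(=C\CC[C@](C)(O)[C@@H]1CC2=C(CC[C@@H](O)C2=O)O1)CC/C=C(\C)C(=O)O | target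

## Step count and least certain steps

Total step count: 12. Longest linear sequence: 8 steps (steps 1 to 6, 11 and 12, from ethyl acetate 1); the side-chain fragment takes 4 steps (steps 7 to 10).

**Step 2 (key step, proposed new method).**
- What may go wrong: the catalyst may not tell the enantiotopic vinyl groups or their faces apart well enough, because the spectator methyl and vinyl groups differ little in size; this would give diastereomers and low enantiomeric purity. Oxygen transfer to an unactivated monosubstituted alkene may be slow, so that unselective background oxidation and catalyst decay compete. Over-oxidation to the bis-epoxide and evaporative loss of the small product are further risks.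
- Fallback (chiral pool and Grignard additions, all known chemistry): it sets out from Grignard reagent 2 and comes back at 5. Commercial methyl (4S)-2,2-dimethyl-1,3-dioxolane-4-carboxylate F1 is converted with N,O-dimethylhydroxylamine hydrochloride and iPrMgCl into the Weinreb amide (4S)-N-methoxy-N,2,2-trimethyl-1,3-dioxolane-4-carboxamide F2, and methylmagnesium bromide then gives the methyl ketone 1-[(4S)-2,2-dimethyl-1,3-dioxolan-4-yl]ethan-1-one F3. Addition of 2 under chelating conditions should follow the Cram chelate model and give (2S)-2-[(4S)-2,2-dimethyl-1,3-dioxolan-4-yl]but-3-en-2-ol F4. If the open Felkin–Anh course prevails instead, the two groups are introduced in the other order: 2 is added to F2 to give the enone 1-[(4S)-2,2-dimethyl-1,3-dioxolan-4-yl]prop-2-en-1-one F5, and methylmagnesium bromide then leads to the same F4. Aqueous acetic acid removes the acetonide to give (2S,3S)-3-methylpent-4-ene-1,2,3-triol F6. Selective sulfonylation of the primary hydroxyl (TsCl, Bu2SnO cat., Et3N) gives (2S,3S)-2,3-dihydroxy-3-methylpent-4-en-1-yl 4-methylbenzenesulfonate F7, and K2CO3 in MeOH closes the oxirane from the C2 oxygen to give 5 with C2 untouched.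

**Step 4.**
- What may go wrong: the ambident dione enolate may be alkylated on oxygen instead of carbon. The opening may also be slow, because the stabilised enolate is a weak nucleophile, so that solvolysis of the epoxide takes over. Silyl migration to the new C2 hydroxyl is possible if the medium becomes too basic.
- Fallback (a carbon-only dione equivalent): it sets out from 6 and comes back at 9. Commercial 1,5-dimethoxycyclohexa-1,4-diene F8 is lithiated at the CH2 between the two enol ethers (tBuLi, THF/HMPA, −78 °C), and the anion opens 6 at CH2 to give (2S,3S)-1-(2,6-dimethoxycyclohexa-2,5-dien-1-yl)-3-methyl-3-(triethylsilyloxy)pent-4-en-2-ol F9. Mild aqueous acid (oxalic acid, THF/H2O) hydrolyses both enol ethers to 8, which cyclodehydrates to 9 as in step 4.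

**Step 5.**
- What may go wrong: the facial selectivity may be poor, because the two remote stereocentres give no bias and reagent control over a cyclic enolate that forms a secondary carbinol can be modest. Partial epimerisation at C5 during quench is a further risk.
- Fallback (asymmetric epoxidation of a neutral silyl dienol ether in place of enolate oxidation): it sets out from 9 and comes back at 11. The kinetic enolate of 9 is trapped with TBSCl to give tert-butyldimethyl{[(2S)-2-[(2S)-2-(triethylsilyloxy)but-3-en-2-yl]-2,3,6,7-tetrahydro-1-benzofuran-4-yl]oxy}silane F10. Shi epoxidation with the fructose-derived ketone catalyst (KHSO5, K2CO3 buffer, MeCN/dimethoxymethane/H2O, 0 °C; the catalyst enantiomer chosen for 5R) oxidises the electron-rich C4=C5 bond in preference to the terminal vinyl group, and the silyloxy epoxide collapses on work-up to 11.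

**Step 11.**
- What may go wrong: the borane may reduce the C4 carbonyl in competition with a hydroboration that is slowed by the neighbouring quaternary carbon. Protodeboronation or β-hydride elimination during the coupling would also lower the return.
- Fallback (catalysed hydroboration to an isolable boronate): it sets out from 12 and comes back at 21. Iridium-catalysed hydroboration with pinacolborane ([Ir(cod)Cl]2, dppm, CH2Cl2, rt), which does not reduce ketones, gives (2S,5R)-2-[(2S)-4-(4,4,5,5-tetramethyl-1,3,2-dioxaborolan-2-yl)-2-(triethylsilyloxy)butan-2-yl]-5-(triethylsilyloxy)-3,5,6,7-tetrahydro-1-benzofuran-4(2H)-one F11. Coupling of F11 with 19 (Pd(OAc)2, SPhos, K3PO4, toluene/H2O, 60 °C) gives 21.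

## Further compounds

F1 | step 2 | methyl (4S)-2,2-dimethyl-1,3-dioxolane-4-carboxylate | COC(=O)[C@@H]1COC(C)(C)O1
F2 | step 2 | (4S)-N-methoxy-N,2,2-trimethyl-1,3-dioxolane-4-carboxamide | CON(C)C(=O)[C@@H]1COC(C)(C)O1
F3 | step 2 | 1-[(4S)-2,2-dimethyl-1,3-dioxolan-4-yl]ethan-1-one | CC(=O)[C@@H]1COC(C)(C)O1
F4 | step 2 | (2S)-2-[(4S)-2,2-dimethyl-1,3-dioxolan-4-yl]but-3-en-2-ol | C=C[C@](C)(O)[C@@H]1COC(C)(C)O1
F5 | step 2 | 1-[(4S)-2,2-dimethyl-1,3-dioxolan-4-yl]prop-2-en-1-one | C=CC(=O)[C@@H]1COC(C)(C)O1
F6 | step 2 | (2S,3S)-3-methylpent-4-ene-1,2,3-triol | C=C[C@](C)(O)[C@@H](O)CO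
F7 | step 2 | (2S,3S)-2,3-dihydroxy-3-methylpent-4-en-1-yl 4-methylbenzenesulfonate | C=C[C@](C)(O)[C@@H](O)COS(=O)(=O)c1ccc(C)cc1
F8 | step 4 | 1,5-dimethoxycyclohexa-1,4-diene | COC1=CCC=C(OC)C1
F9 | step 4 | (2S,3S)-1-(2,6-dimethoxycyclohexa-2,5-dien-1-yl)-3-methyl-3-(triethylsilyloxy)pent-4-en-2-ol | C=C[C@](C)(O[Si](CC)(CC)CC)[C@@H](O)CC1C(OC)=CCC=C1OC
F10 | step 5 | tert-butyldimethyl{[(2S)-2-[(2S)-2-(triethylsilyloxy)but-3-en-2-yl]-2,3,6,7-tetrahydro-1-benzofuran-4-yl]oxy}silane | C=C[C@](C)(O[Si](CC)(CC)CC)[C@@H]1CC2=C(CCC=C2O[Si](C)(C)C(C)(C)C)O1
F11 | step 11 | (2S,5R)-2-[(2S)-4-(4,4,5,5-tetramethyl-1,3,2-dioxaborolan-2-yl)-2-(triethylsilyloxy)butan-2-yl]-5-(triethylsilyloxy)-3,5,6,7-tetrahydro-1-benzofuran-4(2H)-one | CC1(C)OB(CC[C@](C)(O[Si](CC)(CC)CC)[C@@H]2CC3=C(CC[C@@H](O[Si](CC)(CC)CC)C3=O)O2)OC1(C)C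
A1 | alternative 1 | (5E)-6,10-dimethylundeca-5,9-dien-2-one (geranylacetone) | CC(=O)CC/C=C(\C)CCC=C(C)C
A2 | alternative 1 | (5E)-1-bromo-6,10-dimethylundeca-5,9-dien-2-one | BrCC(=O)CC/C=C(\C)CCC=C(C)C
A3 | alternative 1 | formaldehyde | C=O
A4 | alternative 1 | (2S)-2-[(4E)-5,9-dimethyldeca-4,8-dienoyl]-3,5,6,7-tetrahydro-1-benzofuran-4(2H)-one | C/C(=C\CCC(=O)[C@@H]1CC2=C(CCCC2=O)O1)CCC=C(C)C
A5 | alternative 2 | (4R)-4-(tert-butyldimethylsilyloxy)-2-{2-[(4S,5S)-2,2,5-trimethyl-5-vinyl-1,3-dioxolan-4-yl]ethyl}cyclohexane-1,3-dione, enol form | OC1=C(CC[C@@H]2OC(C)(C)O[C@@]2(C)C=C)C(=O)[C@H](O[Si](C)(C)C(C)(C)C)CC1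
A6 | alternative 2 | (4R)-4-(tert-butyldimethylsilyloxy)-2-{[(4S,5S)-2,2,5-trimethyl-5-vinyl-1,3-dioxolan-4-yl]methyl}cyclohexane-1,3-dione, enol form | OC1=C(C[C@@H]2OC(C)(C)O[C@@]2(C)C=C)C(=O)[C@H](O[Si](C)(C)C(C)(C)C)CC1
A7 | alternative 3 | (2Z,6E)-3,7,11-trimethyldodeca-2,6,10-trien-1-ol | CC(C)=CCC/C(C)=C/CC/C(C)=C\CO
A8 | alternative 3 | (2E,6E)-3,7,11-trimethyldodeca-2,6,10-trien-1-ol | CC(C)=CCC/C(C)=C/CC/C(C)=C/CO
A9 | alternative 3 | {(2R,3S)-3-[(3E)-4,8-dimethylnona-3,7-dien-1-yl]-3-methyloxiran-2-yl}methanol | CC(C)=CCC/C(C)=C/CC[C@]1(C)O[C@@H]1CO
A10 | alternative 3 | (2S)-2-[(2S,5E)-2-hydroxy-6,10-dimethylundeca-5,9-dien-2-yl]-3,5,6,7-tetrahydro-1-benzofuran-4(2H)-one | C/C(=C\CC[C@](C)(O)[C@@H]1CC2=C(CCCC2=O)O1)CCC=C(C)C
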